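**Retrosynthetic overview**
- Target ⇐ mild hydrolysis of an allylic dimethyl acetal; the acetate comes from a silyl-protected (S)-benzylic alcohol, the exo-methylene from a C2 ketone, the isovalerate from the C3 alcohol.
- The 2-acyl-3-hydroxy-2,3-dihydrobenzofuran ⇐ intramolecular (S)-proline enamine aldol (C2–C3 bond, 5-enolexo) of an aryloxymethyl ketone onto the ortho aldehyde; this sets C2 and C3 (cis).
- Aldol substrate ⇐ O-alkylation joining fragment A (silyl-protected (S)-5-(1-hydroxyethyl)salicylaldehyde) with fragment B (3-bromo-1,1-dimethoxypropan-2-one).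
- Fragment A ⇐ 4'-hydroxyacetophenone (asymmetric transfer hydrogenation, silylation, ortho-formylation); fragment B ⇐ 1,1-dimethoxypropan-2-one (bromination).
- Ring order: the benzene ring is bought; the dihydrofuran ring is the only ring formed, in step 6.

Assumption: the SMILES is read as (2R,3R) at the dihydrofuran (2,3-cis) and (S) at the acetoxy-bearing benzylic carbon.

**Step 1**
Reactants: 1 4'-hydroxyacetophenone
Product: 2 4-[(1S)-1-hydroxyethyl]phenol
Conditions: RuCl[(S,S)-TsDPEN](p-cymene) (0.5 mol%), HCO2H/Et3N (5:2), 30 °C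
Reagents that add atoms: none
Why: Noyori asymmetric transfer hydrogenation of an aryl methyl ketone, in which the (S,S) catalyst delivers hydride to the Re face and sets the benzylic centre as S.

**Step 2**
Reactants: 2 4-[(1S)-1-hydroxyethyl]phenol
Product: 4 4-[(1S)-1-{[tert-butyl(dimethyl)silyl]oxy}ethyl]phenol, via bis-silyl ether 3 (not isolated)
Conditions: TBSCl (2.4 equiv), imidazole, DMF, rt; aqueous wash; then K2CO3 (0.5 equiv), MeOH, rt
Reagents that add atoms: tert-butyldimethylsilyl chloride, CC(C)(C)[Si](C)(C)Cl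
Why: Exhaustive silylation followed by base-catalysed methanolysis, which removes only the far more labile aryl silyl ether; the C–O bond of the stereocentre is never broken.

**Step 3**
Reactants: 4 4-[(1S)-1-{[tert-butyl(dimethyl)silyl]oxy}ethyl]phenol
Product: 5 5-[(1S)-1-{[tert-butyl(dimethyl)silyl]oxy}ethyl]-2-hydroxybenzaldehyde
Conditions: MgCl2, Et3N, paraformaldehyde, THF, reflux; dilute aqueous acid work-up
Reagents that add atoms: paraformaldehyde (as formaldehyde), C=O
Why: Magnesium-phenoxide-directed ortho-formylation (Casnati–Skattebøl), ortho-hydroxymethylation then hydride transfer to a second formaldehyde; the para position is blocked and the silyl ether keeps the benzylic alcohol out of the redox step.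

**Step 4**
Reactants: 6 1,1-dimethoxypropan-2-one
Product: 7 3-bromo-1,1-dimethoxypropan-2-one
Conditions: Br2, MeOH, 0 °C → rt; aqueous K2CO3 work-up
Reagents that add atoms: bromine, BrBr
Why: Acid-catalysed electrophilic α-bromination of a methyl ketone in methanol, which takes place at the methyl group.

**Step 5**
Reactants: 5 5-[(1S)-1-{[tert-butyl(dimethyl)silyl]oxy}ethyl]-2-hydroxybenzaldehyde; 7 3-bromo-1,1-dimethoxypropan-2-one
Product: 8 5-[(1S)-1-{[tert-butyl(dimethyl)silyl]oxy}ethyl]-2-(3,3-dimethoxy-2-oxopropoxy)benzaldehyde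
Conditions: K2CO3, acetone, 0 °C → rt
Reagents that add atoms: none
Why: Williamson O-alkylation (SN2) of the salicylaldehyde phenoxide by a highly reactive α-bromo ketone joins fragments A and B; mild base at low temperature avoids premature aldolisation.

**Step 6**
Reactants: 8 5-[(1S)-1-{[tert-butyl(dimethyl)silyl]oxy}ethyl]-2-(3,3-dimethoxy-2-oxopropoxy)benzaldehyde
Product: 9 1-[(2S,3R)-5-[(1S)-1-{[tert-butyl(dimethyl)silyl]oxy}ethyl]-3-hydroxy-2,3-dihydro-1-benzofuran-2-yl]-2,2-dimethoxyethan-1-one (2,3-cis)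
Conditions: (S)-proline (30 mol%), DMF, rt
Reagents that add atoms: none
Why: Proline enamine intramolecular aldol (5-enolexo, Houk–List model): the enamine forms on the ArOCH2 side with O trans to N and attacks the ortho aldehyde on the face bearing the carboxylic acid, whose hydrogen bond to the aldehyde oxygen places acyl and OH cis, giving (2S,3R).

**Step 7**
Reactants: 9 1-[(2S,3R)-5-[(1S)-1-{[tert-butyl(dimethyl)silyl]oxy}ethyl]-3-hydroxy-2,3-dihydro-1-benzofuran-2-yl]-2,2-dimethoxyethan-1-one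
Product: 10 (2S,3R)-5-[(1S)-1-{[tert-butyl(dimethyl)silyl]oxy}ethyl]-2-(dimethoxyacetyl)-2,3-dihydro-1-benzofuran-3-yl 3-methylbutanoate
Conditions: 3-methylbutanoyl chloride, pyridine, CH2Cl2, 0 °C
Reagents that add atoms: 3-methylbutanoyl chloride, CC(C)CC(Cl)=O
Why: Acylation through the acylpyridinium ion esterifies the C3 alcohol with retention, and the weak base at 0 °C is meant to avoid enolisation at C2 and β-elimination to the benzofuran.

**Step 8**
Reactants: 10 (2S,3R)-5-[(1S)-1-{[tert-butyl(dimethyl)silyl]oxy}ethyl]-2-(dimethoxyacetyl)-2,3-dihydro-1-benzofuran-3-yl 3-methylbutanoate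
Product: 11 (2R,3R)-5-[(1S)-1-{[tert-butyl(dimethyl)silyl]oxy}ethyl]-2-(3,3-dimethoxyprop-1-en-2-yl)-2,3-dihydro-1-benzofuran-3-yl 3-methylbutanoate
Conditions: Cp2Ti(μ-Cl)(μ-CH2)AlMe2 (Tebbe reagent, 1.3 equiv), pyridine (cat.), THF/toluene, −40 → 0 °C; aq. NaHCO3
Reagents that add atoms: Cp2Ti(μ-Cl)(μ-CH2)AlMe2, C[Al-]1(C)C[Ti](C2C=CC=C2)(C2C=CC=C2)[Cl+]1
Why: Non-basic titanium-methylidene carbonyl methylenation (Tebbe olefination) converts the ketone faster than the ester at low temperature without epimerising C2; the C2 descriptor becomes R only because the CIP ranking of its substituents changes.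

**Step 9**
Reactants: 11 (2R,3R)-5-[(1S)-1-{[tert-butyl(dimethyl)silyl]oxy}ethyl]-2-(3,3-dimethoxyprop-1-en-2-yl)-2,3-dihydro-1-benzofuran-3-yl 3-methylbutanoate
Product: 13 (2R,3R)-5-[(1S)-1-(acetyloxy)ethyl]-2-(3,3-dimethoxyprop-1-en-2-yl)-2,3-dihydro-1-benzofuran-3-yl 3-methylbutanoate, via benzylic alcohol 12 (not isolated)
Conditions: Bu4NF, AcOH, THF, 0 °C → rt; then Ac2O, Et3N, DMAP (cat.), rt
Reagents that add atoms: acetic anhydride, CC(=O)OC(C)=O
Why: Buffered fluoride desilylation breaks the Si–O bond, not the benzylic C–O bond, so the S centre is retained, and DMAP-catalysed acetylation caps the freed alcohol while the aldehyde is still masked.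

**Step 10**
Reactants: 13 (2R,3R)-5-[(1S)-1-(acetyloxy)ethyl]-2-(3,3-dimethoxyprop-1-en-2-yl)-2,3-dihydro-1-benzofuran-3-yl 3-methylbutanoate
Product: 14 (2R,3R)-5-[(1S)-1-(acetyloxy)ethyl]-2-(3-oxoprop-1-en-2-yl)-2,3-dihydro-1-benzofuran-3-yl 3-methylbutanoate
Conditions: PPTS (cat.), acetone/H2O (10:1), rt
Reagents that add atoms: water, O
Why: Acid-catalysed hydrolysis of the allylic dimethyl acetal through a conjugation-stabilised oxocarbenium ion frees the enal under conditions chosen to be too mild to ionise the benzylic esters, and no stereocentre is touched.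

**Compound list**
1 | 4'-hydroxyacetophenone | CC(=O)c1ccc(O)cc1 | starting material
2 | 4-[(1S)-1-hydroxyethyl]phenol | C[C@H](O)c1ccc(O)cc1 | intermediate
3 | tert-butyl{4-[(1S)-1-{[tert-butyl(dimethyl)silyl]oxy}ethyl]phenoxy}dimethylsilane (bis-silyl ether) | C[C@H](O[Si](C)(C)C(C)(C)C)c1ccc(O[Si](C)(C)C(C)(C)C)cc1 | intermediate
4 | 4-[(1S)-1-{[tert-butyl(dimethyl)silyl]oxy}ethyl]phenol | C[C@H](O[Si](C)(C)C(C)(C)C)c1ccc(O)cc1 | intermediate
5 | 5-[(1S)-1-{[tert-butyl(dimethyl)silyl]oxy}ethyl]-2-hydroxybenzaldehyde | C[C@H](O[Si](C)(C)C(C)(C)C)c1ccc(O)c(C=O)c1 | intermediate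
6 | 1,1-dimethoxypropan-2-one | COC(OC)C(C)=O | starting material
7 | 3-bromo-1,1-dimethoxypropan-2-one | COC(OC)C(=O)CBr | intermediate
8 | 5-[(1S)-1-{[tert-butyl(dimethyl)silyl]oxy}ethyl]-2-(3,3-dimethoxy-2-oxopropoxy)benzaldehyde | COC(OC)C(=O)COc1ccc([C@H](C)O[Si](C)(C)C(C)(C)C)cc1C=O | intermediate
9 | 1-[(2S,3R)-5-[(1S)-1-{[tert-butyl(dimethyl)silyl]oxy}ethyl]-3-hydroxy-2,3-dihydro-1-benzofuran-2-yl]-2,2-dimethoxyethan-1-one | COC(OC)C(=O)[C@H]1Oc2ccc([C@H](C)O[Si](C)(C)C(C)(C)C)cc2[C@H]1O | intermediate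
10 | (2S,3R)-5-[(1S)-1-{[tert-butyl(dimethyl)silyl]oxy}ethyl]-2-(dimethoxyacetyl)-2,3-dihydro-1-benzofuran-3-yl 3-methylbutanoate | COC(OC)C(=O)[C@H]1Oc2ccc([C@H](C)O[Si](C)(C)C(C)(C)C)cc2[C@H]1OC(=O)CC(C)C | intermediate
11 | (2R,3R)-5-[(1S)-1-{[tert-butyl(dimethyl)silyl]oxy}ethyl]-2-(3,3-dimethoxyprop-1-en-2-yl)-2,3-dihydro-1-benzofuran-3-yl 3-methylbutanoate | C=C(C(OC)OC)[C@H]1Oc2ccc([C@H](C)O[Si](C)(C)C(C)(C)C)cc2[C@H]1OC(=O)CC(C)C | intermediate
12 | (2R,3R)-2-(3,3-dimethoxyprop-1-en-2-yl)-5-[(1S)-1-hydroxyethyl]-2,3-dihydro-1-benzofuran-3-yl 3-methylbutanoate | C=C(C(OC)OC)[C@H]1Oc2ccc([C@H](C)O)cc2[C@H]1OC(=O)CC(C)C | intermediate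
13 | (2R,3R)-5-[(1S)-1-(acetyloxy)ethyl]-2-(3,3-dimethoxyprop-1-en-2-yl)-2,3-dihydro-1-benzofuran-3-yl 3-methylbutanoate | C=C(C(OC)OC)[C@H]1Oc2ccc([C@H](C)OC(C)=O)cc2[C@H]1OC(=O)CC(C)C | intermediate
14 | (2R,3R)-5-[(1S)-1-(acetyloxy)ethyl]-2-(3-oxoprop-1-en-2-yl)-2,3-dihydro-1-benzofuran-3-yl 3-methylbutanoate | C=C(C=O)[C@H]1Oc2ccc([C@H](C)OC(C)=O)cc2[C@H]1OC(=O)CC(C)C | target

**Step count**
Total steps: 10 (fragment A: steps 1–3; fragment B: step 4; union: step 5; steps 6–10 after the union).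
Longest linear sequence: 9 (steps 1, 2, 3, 5, 6, 7, 8, 9, 10).

**Three steps most likely to fail, with fallbacks**

Step 6 (cis selectivity of the aldol; dehydration to the benzofuran is the side reaction). The fallback sets out from 8 and comes back at 10. If the proline closure gives the 2,3-trans aldol 1-[(2S,3S)-5-[(1S)-1-{[tert-butyl(dimethyl)silyl]oxy}ethyl]-3-hydroxy-2,3-dihydro-1-benzofuran-2-yl]-2,2-dimethoxyethan-1-one F1, its C2 is still S, because C2 is fixed by the enamine face and only the aldehyde face differs. F1 is then esterified with 3-methylbutanoic acid under Mitsunobu conditions (PPh3, DIAD, toluene, 0 °C). The SN2 displacement inverts C3 and gives 10 directly, so C3 is set by inversion instead of by the aldol and step 7 is not needed for this material.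

Step 7 (the β-acyloxy ketone 10 can lose the ester by enolisation at C2 and aromatise). The fallback sets out from 9 and comes back at 11, and it never forms a β-acyloxy ketone. The alcohol of 9 is silylated (Et3SiOTf, 2,6-lutidine, CH2Cl2, −78 °C) to 1-[(2S,3R)-5-[(1S)-1-{[tert-butyl(dimethyl)silyl]oxy}ethyl]-3-[(triethylsilyl)oxy]-2,3-dihydro-1-benzofuran-2-yl]-2,2-dimethoxyethan-1-one F2, in which silyloxide is a poor leaving group. F2 is methylenated with Cp2Ti(μ-Cl)(μ-CH2)AlMe2 to tert-butyl{(1S)-1-[(2R,3R)-2-(3,3-dimethoxyprop-1-en-2-yl)-3-[(triethylsilyl)oxy]-2,3-dihydro-1-benzofuran-5-yl]ethoxy}dimethylsilane F3. The triethylsilyl ether alone is then cleaved (HF·pyridine, pyridine, THF, 0 °C) to (2R,3R)-5-[(1S)-1-{[tert-butyl(dimethyl)silyl]oxy}ethyl]-2-(3,3-dimethoxyprop-1-en-2-yl)-2,3-dihydro-1-benzofuran-3-ol F4. F4 no longer has an acidic C2–H next to a carbonyl and is acylated with 3-methylbutanoyl chloride (pyridine, DMAP) to give 11.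

Step 8 (hindered ketone; competing attack on the ester or Lewis-acid damage by the aluminium component). The fallback sets out from 10 and comes back at 11, and it replaces the titanium carbene by a Peterson addition–elimination. Me3SiCH2MgCl premixed with anhydrous CeCl3 (THF, −78 °C) adds to the ketone in preference to the ester and without enolisation. The adduct is (2S,3R)-5-[(1S)-1-{[tert-butyl(dimethyl)silyl]oxy}ethyl]-2-[2-hydroxy-1,1-dimethoxy-3-(trimethylsilyl)propan-2-yl]-2,3-dihydro-1-benzofuran-3-yl 3-methylbutanoate F5, obtained as both epimers at the new carbinol carbon. Mild acid (PPTS, CH2Cl2, rt) then eliminates trimethylsilanol from either epimer to give 11.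

**Further compounds**
F1 | step 6 | 1-[(2S,3S)-5-[(1S)-1-{[tert-butyl(dimethyl)silyl]oxy}ethyl]-3-hydroxy-2,3-dihydro-1-benzofuran-2-yl]-2,2-dimethoxyethan-1-one | COC(OC)C(=O)[C@H]1Oc2ccc([C@H](C)O[Si](C)(C)C(C)(C)C)cc2[C@@H]1O
F2 | step 7 | 1-[(2S,3R)-5-[(1S)-1-{[tert-butyl(dimethyl)silyl]oxy}ethyl]-3-[(triethylsilyl)oxy]-2,3-dihydro-1-benzofuran-2-yl]-2,2-dimethoxyethan-1-one | COC(OC)C(=O)[C@H]1Oc2ccc([C@H](C)O[Si](C)(C)C(C)(C)C)cc2[C@H]1O[Si](CC)(CC)CC
F3 | step 7 | tert-butyl{(1S)-1-[(2R,3R)-2-(3,3-dimethoxyprop-1-en-2-yl)-3-[(triethylsilyl)oxy]-2,3-dihydro-1-benzofuran-5-yl]ethoxy}dimethylsilane | C=C(C(OC)OC)[C@H]1Oc2ccc([C@H](C)O[Si](C)(C)C(C)(C)C)cc2[C@H]1O[Si](CC)(CC)CC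
F4 | step 7 | (2R,3R)-5-[(1S)-1-{[tert-butyl(dimethyl)silyl]oxy}ethyl]-2-(3,3-dimethoxyprop-1-en-2-yl)-2,3-dihydro-1-benzofuran-3-ol | C=C(C(OC)OC)[C@H]1Oc2ccc([C@H](C)O[Si](C)(C)C(C)(C)C)cc2[C@H]1O
F5 | step 8 | (2S,3R)-5-[(1S)-1-{[tert-butyl(dimethyl)silyl]oxy}ethyl]-2-[2-hydroxy-1,1-dimethoxy-3-(trimethylsilyl)propan-2-yl]-2,3-dihydro-1-benzofuran-3-yl 3-methylbutanoate (both epimers at the carbinol carbon) | COC(OC)C(O)(C[Si](C)(C)C)[C@H]1Oc2ccc([C@H](C)O[Si](C)(C)C(C)(C)C)cc2[C@H]1OC(=O)CC(C)C
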